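All constants are assumed; the rest is arithmetic.

Amounts came first: the four set-ups below took the same charge and differed in vessel and in how the reagent entered.

all flasks: left-handed substrate 0.050 M; free catalyst 1.2 mol%; racemization catalyst 0.05 mol%; right-handed substrate 0.050 M
- west: reagent 3.00 equiv; time 12 h; a closed flask charged with all of it at once and left for 12 h
- east: reagent 3.00 equiv; time 12 h; plug flow through a tube for 12 h, no back-mixing
- south-west: reagent 3.00 equiv; a single well-mixed tank run continuously and read at steady state, 12 h in it on average
- south: reagent 3.00 equiv (fed, over 12.0 h); time 12 h; a stirred flask in which reagent is dosed at a steady rate over 12.0 h without added volume, worked up at 12 h

- the set-up with the highest amount of left-handed product at the outlet or at the end, in percent of the left-handed substrate and right-handed substrate together put in ("none" if the first two lie within 2 percentage points) (west / east / south-west / south / none)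
- amount of left-handed product at the outlet or at the end, in percent of the left-handed substrate and right-handed substrate together put in, west
- amount of left-handed product at the outlet or at the end, in percent of the left-handed substrate and right-handed substrate together put in, east
- amount of left-handed product at the outlet or at the end, in percent of the left-handed substrate and right-handed substrate together put in, south-west
- amount of left-handed product at the outlet or at the end, in percent of the left-handed substrate and right-handed substrate together put in, south

    reagent + free catalyst + right-handed substrate → free catalyst + right-handed product (k1 = 33 L² mol⁻² s⁻¹)
    left-handed substrate + racemization catalyst ⇌ right-handed substrate + racemization catalyst, rate k2*[racemization catalyst]*[left-handed substrate] forward; the back reaction follows from the equilibrium constant (k2 = 21 L mol⁻¹ s⁻¹)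
    reagent + free catalyst + left-handed substrate → free catalyst + left-handed product (k3 = 79 L² mol⁻² s⁻¹)

- free catalyst is single-handed; left-handed substrate and right-handed substrate are mirror images of each other, charged as a racemate, each of them at the stated concentration
- the stated concentrations are those of everything mixed, before any reaction; amounts are the same in each set-up
- the feed brings no volume worth counting
- run time (west): 12 h

Which charge would end first? I set 0.150 M of reagent against 0.100 M of the two substrate forms together, so the substrate was the limiting reagent, and the question became how the product divided between its hands.

Could racemization keep up? Free catalyst is regenerated in each step, so at a given reagent concentration each substrate form is acylated pseudo-first-order, at a frequency proportional to that concentration. At the charge in west, the forward half-life of racemization was 0.37 h against 0.0271 h for acylation of left-handed substrate, which gave d = 0.0738 for the racemization number, the racemization frequency divided by the acylation frequency of left-handed substrate.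

What yield did that number mean? At constant d and full conversion, the two linear rate equations give the left-handed share Y = (1 + 2sd)/(2(1 + d + sd)), with selectivity factor s = 2.39. In west and east the reagent fell to 0.0500 M, so d rose to 0.222, and I bracketed both between 54.1% and 58.8%. I put the south-west tank near the upper end, reckoning its d at the outlet reagent level.

Could dosing raise d? The reagent half-lives reckoned for west, 0.081 h by the left-handed step and 0.19 h by the right-handed step, hold for the same free catalyst and substrate charge in south, and against the dose of 12.0 h there they meant that, while substrate stood near its charge, reagent was used as it arrived. That gave south a starting d of 10.7 and Y of 70.0%, so I ranked south first.

The forecast, holding that “Slow reagent dosing starves the acylation”, gave 52.7% for west and 52.7% for east, below my bracket, with 53.2% for south-west and 67.2% for south, naming south as best.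

The simulation gave 56.9% in west, 56.9% in east, 57.9% in south-west and 68.8% in south, so south led.

West, with d running from 0.0738 to 0.222, had its reagent at 33% of its charge at the end. Its neighbour took 12.0 equiv of reagent, which cut d to 0.0185 at the start and left it at 0.0222 at the end. Y then put that flask between 51.2% and 51.4%. The neighbour ended with 83% of its reagent still there, 48.6% right-handed product and 51.4% left-handed product.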